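**Retrosynthetic overview**
1. The last bond made is C5'–Cl: electrophilic chlorination of the deschloro depside at the only aromatic carbon of the molecule that still bears hydrogen.
2. Ring B is cut at C1'–C2' and C5'–C6'. The strategy rests on the placement of its oxygens: the 2'-methoxy oxygen is ortho and the 4'-hydroxy oxygen para to the ester-bearing carbon C1', with the C3' methyl between them and the C6' methyl on the other side of C1'. This is the pattern a 1,1-dimethoxy-2-methyl-3-siloxybutadiene leaves on a but-2-ynoate after (4+2) cycloaddition and loss of methanol.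
3. The dienophile is the but-2-ynoate ester of the ring A phenol at O4. Ring A comes from methyl atrarate by C5 formylation and hydrogenolysis to the methyl group.
4. The diene comes from trimethyl orthopropionate: ketene acetal, C-acetylation with acetyl chloride, O-silylation.
5. Ring order: ring A is bought as an arene; ring B is the only ring formed, in step 7.

Key step: step 7

Assumption: the 2-hydroxyl of ring A is carried unprotected throughout, because its hydrogen bond to the ester carbonyl makes it a poor nucleophile and a weak acid. Ring A keeps the benzoate numbering of methyl atrarate; ring B carries primed locants with C1' as the carbonyl-bearing carbon.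

**Route**

Step 1
Reactants: 1 methyl 2,4-dihydroxy-3,6-dimethylbenzoate (methyl atrarate)
Product: 3 methyl 5-formyl-2,4-dihydroxy-3,6-dimethylbenzoate, via 5-[chloro(methoxy)methyl] arene 2 (not isolated)
Conditions: Cl2CHOMe, TiCl4, CH2Cl2, −10 °C to rt; then ice-cold 1 M HCl
Reagents that add atoms: dichloromethyl methyl ether, COC(Cl)Cl; water, O
Why: Rieche formylation, in which TiCl4-activated dichloromethyl methyl ether attacks C5, the only free ring position (ortho to the 4-hydroxyl, para to the 2-hydroxyl), and the α-chloro ether 2 is hydrolysed to the aldehyde on aqueous work-up; the reaction is known to tolerate a flanking methyl group, as in the formylation of mesitylene.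

Step 2
Reactants: 3 methyl 5-formyl-2,4-dihydroxy-3,6-dimethylbenzoate
Product: 5 methyl 2,4-dihydroxy-3,5,6-trimethylbenzoate, via 5-(hydroxymethyl) arene 4 (not isolated)
Conditions: H2 (3 bar), 10% Pd/C, AcOH, cat. HCl, 40 °C
Reagents that add atoms: none
Why: Catalytic hydrogenolysis of an electron-rich ortho-hydroxybenzaldehyde, in which the aldehyde is hydrogenated to benzylic alcohol 4 and its C–O bond, labilized by the ortho and para hydroxyls, is cleaved on palladium to the methyl group while the ester and the arene should stay untouched.

Step 3
Reactants: 5 methyl 2,4-dihydroxy-3,5,6-trimethylbenzoate; 6 but-2-ynoic acid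
Product: 8 methyl 4-(but-2-ynoyloxy)-2-hydroxy-3,5,6-trimethylbenzoate, via but-2-ynoyl O-acylisourea 7 (not isolated)
Conditions: DCC, DMAP (cat.), CH2Cl2, 0 °C to rt
Reagents that add atoms: none
Why: Steglich esterification, in which O-acylisourea 7 passes the butynoyl group through DMAP to the 4-hydroxyl, the more acidic and non-chelated phenol, whereas the 2-hydroxyl is held in a hydrogen bond to the ester carbonyl; aryl alk-2-ynoates are routinely made this way with DMAP kept catalytic and the temperature low.

Step 4
Reactants: 9 trimethyl orthopropionate (1,1,1-trimethoxypropane)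
Product: 10 1,1-dimethoxyprop-1-ene
Conditions: Al(OMe)3 (cat.), neat, reflux under a fractionating column with continuous removal of MeOH; then fractional distillation
Reagents that add atoms: none
Why: Dealcoholation of an orthoester to a ketene acetal, in which the aluminium alkoxide ionizes one methoxy group and the alpha proton is lost, the equilibrium being pulled over by distilling out methanol; it is the same elimination that opens the Johnson–Claisen rearrangement.

Step 5
Reactants: 10 1,1-dimethoxyprop-1-ene; 11 acetyl chloride
Product: 12 4,4-dimethoxy-3-methylbut-3-en-2-one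
Conditions: Et3N, Et2O, 0 °C to rt
Reagents that add atoms: none
Why: C-Acylation of a ketene acetal, in which the electron-rich beta carbon of 10 attacks acetyl chloride and the resulting dimethoxycarbenium ion loses its doubly activated alpha proton to Et3N, giving the push–pull acylketene acetal.

Step 6
Reactants: 12 4,4-dimethoxy-3-methylbut-3-en-2-one
Product: 14 1,1-dimethoxy-2-methyl-3-(trimethylsilyloxy)buta-1,3-diene, via lithium dienolate 13 (not isolated)
Conditions: LDA, THF, −78 °C; then TMSCl, −78 °C to rt; non-aqueous work-up, distillation under reduced pressure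
Reagents that add atoms: chlorotrimethylsilane, C[Si](C)(C)Cl
Why: Kinetic enolization and O-silylation, in which LDA deprotonates the acetyl methyl group (the kinetically most acidic site) and the cross-conjugated lithium dienolate 13 is trapped on oxygen by TMSCl, as in the standard preparation of 1,1-dimethoxy-3-siloxybutadienes.

Step 7
Reactants: 8 methyl 4-(but-2-ynoyloxy)-2-hydroxy-3,5,6-trimethylbenzoate; 14 1,1-dimethoxy-2-methyl-3-(trimethylsilyloxy)buta-1,3-diene
Product: 17 methyl 2-hydroxy-4-[(4-hydroxy-2-methoxy-3,6-dimethylbenzoyl)oxy]-3,5,6-trimethylbenzoate, via dimethoxy cyclohexa-1,4-diene cycloadduct 15 (not isolated), via aryl trimethylsilyl ether 16 (not isolated)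
Conditions: 14 (3 equiv), toluene (concentrated), 110 °C, sealed tube; then 1 M HCl, THF, rt
Reagents that add atoms: none
Why: This is a thermal, concerted but asynchronous (4+2) cycloaddition of the kind long used to make 4-hydroxy-2-alkoxybenzoates from 1,1-dialkoxy-3-siloxybutadienes and alk-2-ynoates: the CH2 terminus C4 of diene 14, onto which both the ketene acetal and the silyl enol ether push electron density, bonds to the methyl-bearing beta carbon of ynoate 8, and the ketene acetal carbon C1 bonds to the alpha carbon. Ring B is thus closed by an intermolecular six-membered cycloaddition that forms C5'–C6' and C1'–C2' in one event and gives 1,4-cyclohexadiene 15, whose ketal carbon and CH2 group stand 1,4 to each other, so that 1,4-elimination of methanol under the reaction conditions should aromatize it to silyl ether 16, and dilute acid then cleaves the aryl O–Si bond to give 17. No stereocenter is present or formed. The selectivity needed is regiochemical (ester carbon flanked by the methoxy carbon and para to the siloxy carbon), and it is secured by the matched polarization of the 1,1,3-trioxygenated diene and the ynoate, the aryl ester making the alkyne a better acceptor than an alkyl butynoate. The chelated 2-hydroxyl of ring A is covered by the excess of diene, any O-silylation there being reversed in the acidic work-up, and the depside ester meets neither base nor nucleophile.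

Step 8
Reactants: 17 methyl 2-hydroxy-4-[(4-hydroxy-2-methoxy-3,6-dimethylbenzoyl)oxy]-3,5,6-trimethylbenzoate
Product: 18 methyl 4-[(5-chloro-4-hydroxy-2-methoxy-3,6-dimethylbenzoyl)oxy]-2-hydroxy-3,5,6-trimethylbenzoate (CNP0121273.0)
Conditions: SO2Cl2 (1.05 equiv), CH2Cl2, 0 °C to rt
Reagents that add atoms: sulfuryl chloride, O=S(=O)(Cl)Cl
Why: Electrophilic aromatic chlorination, in which sulfuryl chloride delivers electrophilic chlorine to C5', the only ring carbon bearing hydrogen and ortho to the free 4'-hydroxyl, while ring A is fully substituted and its phenol is deactivated by chelation and by two ester groups, so one equivalent should stop at the monochloride.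

**Compound list**
1 | methyl 2,4-dihydroxy-3,6-dimethylbenzoate (methyl atrarate) | COC(=O)c1c(C)cc(O)c(C)c1O | starting material
2 | methyl 5-[chloro(methoxy)methyl]-2,4-dihydroxy-3,6-dimethylbenzoate (racemic, not isolated) | COC(=O)c1c(C)c(C(Cl)OC)c(O)c(C)c1O | intermediate
3 | methyl 5-formyl-2,4-dihydroxy-3,6-dimethylbenzoate | COC(=O)c1c(C)c(C=O)c(O)c(C)c1O | intermediate
4 | methyl 2,4-dihydroxy-5-(hydroxymethyl)-3,6-dimethylbenzoate (not isolated) | COC(=O)c1c(C)c(CO)c(O)c(C)c1O | intermediate
5 | methyl 2,4-dihydroxy-3,5,6-trimethylbenzoate | COC(=O)c1c(C)c(C)c(O)c(C)c1O | intermediate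
6 | but-2-ynoic acid | CC#CC(=O)O | starting material
7 | O-(but-2-ynoyl)-N,N'-dicyclohexylisourea (not isolated) | CC#CC(=O)OC(=NC1CCCCC1)NC1CCCCC1 | intermediate
8 | methyl 4-(but-2-ynoyloxy)-2-hydroxy-3,5,6-trimethylbenzoate | COC(=O)c1c(C)c(C)c(OC(=O)C#CC)c(C)c1O | intermediate
9 | trimethyl orthopropionate (1,1,1-trimethoxypropane) | CCC(OC)(OC)OC | starting material
10 | 1,1-dimethoxyprop-1-ene | CC=C(OC)OC | intermediate
11 | acetyl chloride | CC(=O)Cl | starting material
12 | 4,4-dimethoxy-3-methylbut-3-en-2-one | CC(=O)C(C)=C(OC)OC | intermediate
13 | lithium 4,4-dimethoxy-3-methylbuta-1,3-dien-2-olate (not isolated) | [Li+].[O-]C(=C)C(C)=C(OC)OC | intermediate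
14 | 1,1-dimethoxy-2-methyl-3-(trimethylsilyloxy)buta-1,3-diene | COC(OC)=C(C)C(=C)O[Si](C)(C)C | intermediate
15 | methyl 4-{[6,6-dimethoxy-2,5-dimethyl-4-(trimethylsilyloxy)cyclohexa-1,4-diene-1-carbonyl]oxy}-2-hydroxy-3,5,6-trimethylbenzoate (not isolated) | COC(=O)c1c(C)c(C)c(OC(=O)C2=C(C)CC(O[Si](C)(C)C)=C(C)C2(OC)OC)c(C)c1O | intermediate
16 | methyl 2-hydroxy-4-{[2-methoxy-3,6-dimethyl-4-(trimethylsilyloxy)benzoyl]oxy}-3,5,6-trimethylbenzoate (not isolated) | COC(=O)c1c(C)c(C)c(OC(=O)c2c(C)cc(O[Si](C)(C)C)c(C)c2OC)c(C)c1O | intermediate
17 | methyl 2-hydroxy-4-[(4-hydroxy-2-methoxy-3,6-dimethylbenzoyl)oxy]-3,5,6-trimethylbenzoate | COC(=O)c1c(C)c(C)c(OC(=O)c2c(C)cc(O)c(C)c2OC)c(C)c1O | intermediate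
18 | methyl 4-[(5-chloro-4-hydroxy-2-methoxy-3,6-dimethylbenzoyl)oxy]-2-hydroxy-3,5,6-trimethylbenzoate | COC(=O)c1c(C)c(C)c(OC(=O)c2c(C)c(Cl)c(O)c(C)c2OC)c(C)c1O | target

**Step count**
Total steps: 8. Longest linear sequence: 5 steps (steps 1, 2, 3, 7, 8; the diene branch, steps 4, 5, 6, joins at step 7 and is equally long).

**Steps most likely to fail**

Step 7. The cycloaddition may be slow, because the ketene acetal terminus of the diene is tetrasubstituted and the ynoate carries a beta methyl group. The diene may then be lost first, by protonation by the ring A phenol or by thermal decomposition. Acyl transfer from the aryl ester to the diene may also compete. The fallback replaces the cycloaddition by a classical depside esterification, setting out from 1 and 5 and coming back at 17. Methyl atrarate 1 is benzylated at the non-chelated 4-hydroxyl (BnBr, K2CO3, acetone) to methyl 4-(benzyloxy)-2-hydroxy-3,6-dimethylbenzoate F1. This is methylated at O2 (MeI, K2CO3, DMF, 60 °C) to methyl 4-(benzyloxy)-2-methoxy-3,6-dimethylbenzoate F2 and saponified (KOH, aqueous DMSO, 90 °C) to 4-(benzyloxy)-2-methoxy-3,6-dimethylbenzoic acid F3. The acid is joined to the 4-hydroxyl of 5 by the trifluoroacetic anhydride method (TFAA, toluene, rt) to give methyl 4-{[4-(benzyloxy)-2-methoxy-3,6-dimethylbenzoyl]oxy}-2-hydroxy-3,5,6-trimethylbenzoate F4. Hydrogenolysis (H2, 10% Pd/C, EtOAc) should then give 17.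

Step 5. Chloride may dealkylate the acylated dimethoxycarbenium ion before it loses its proton, which leads to the beta-keto ester. The amine may also dehydrochlorinate acetyl chloride to ketene and so use up the acylating agent. The fallback builds the same enone from a dichloroalkene, setting out from 11 and coming back at 12. Acetyl chloride 11 is added to commercial 1,1-dichloroprop-1-ene under Friedel–Crafts conditions (AlCl3, CH2Cl2, 0 °C) to give racemic 4,4,4-trichloro-3-methylbutan-2-one F5. Dehydrochlorination (Et3N, Et2O) gives 4,4-dichloro-3-methylbut-3-en-2-one F6. Double addition–elimination with NaOMe (2 equiv, MeOH, 0 °C) should then give 12.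

Step 4. The elimination may stall because methanol re-adds to the ketene acetal, and prolonged heating with the Lewis acid may oligomerize the product. The fallback makes the ketene acetal by reductive elimination and not by dealcoholation, setting out from 9 and coming back at 10. Orthoester 9 is brominated at the alpha carbon (Br2, pyridine) to racemic 2-bromo-1,1,1-trimethoxypropane F7. Sodium (dispersion, refluxing Et2O) then removes bromide and one methoxide to give 10, which is distilled.

**Further compounds**
F1 | step 7 | methyl 4-(benzyloxy)-2-hydroxy-3,6-dimethylbenzoate | COC(=O)c1c(C)cc(OCc2ccccc2)c(C)c1O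
F2 | step 7 | methyl 4-(benzyloxy)-2-methoxy-3,6-dimethylbenzoate | COC(=O)c1c(C)cc(OCc2ccccc2)c(C)c1OC
F3 | step 7 | 4-(benzyloxy)-2-methoxy-3,6-dimethylbenzoic acid | OC(=O)c1c(C)cc(OCc2ccccc2)c(C)c1OC
F4 | step 7 | methyl 4-{[4-(benzyloxy)-2-methoxy-3,6-dimethylbenzoyl]oxy}-2-hydroxy-3,5,6-trimethylbenzoate | COC(=O)c1c(C)c(C)c(OC(=O)c2c(C)cc(OCc3ccccc3)c(C)c2OC)c(C)c1O
F5 | step 5 | 4,4,4-trichloro-3-methylbutan-2-one (racemic) | CC(=O)C(C)C(Cl)(Cl)Cl
F6 | step 5 | 4,4-dichloro-3-methylbut-3-en-2-one | CC(=O)C(C)=C(Cl)Cl
F7 | step 4 | 2-bromo-1,1,1-trimethoxypropane (racemic) | CC(Br)C(OC)(OC)OC
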